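**Plan**

1. The 3-oxopropyl chain and the isopropylidene group are cut together. The target is a hex-5-enal whose C=C is the exocyclic C=C(CH3)2 and whose C-4 is the ring CH, which is an oxy-Cope retron. Undoing the shift gives a ring C=CH double bond whose sp2 carbon carries a C(CH3)2–CH(OSiR3)–CH=CH2 arm.
2. That ring double bond lies opposite the ring CH2–CH(CH3) edge, so the six-membered ring is a cyclohexene [4+2] adduct. The ring CH2–CH2 bond and the bond from CH(CH3) to the quaternary carbon are cut, giving a 2,4-disubstituted penta-1,3-diene and acrolein; the ring methyl is the reduced formyl group.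
3. The aryl ether is cut at the allylic stage (Mitsunobu reaction with isofraxidin). The diene is cut at its central sp2–sp2 bond (enol triflate plus alkenylalane from propargyl alcohol). The triflate arm comes from an aldol of 3-methylbutan-2-one with acrolein.
4. Forward order: the chain is assembled (steps 1–6), the ring is formed by the cycloaddition (step 7), CHO is reduced to CH3 (steps 8–9), and the [3,3] shift creates the chain, the exocyclic alkene and the last stereocentre (step 10).
5. Stereochemistry: the quaternary carbon and the adjacent CH(CH3) come from the (E)-alkene (syn-carboalumination) and the endo, catalyst-controlled cycloaddition. The chain-bearing CH comes from the face-selective [3,3] shift. The silyloxy carbon is not controlled and is erased.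

Key step: step 7

Remark: the silyloxy-bearing carbon of the rearrangement handle is carried in both configurations (racemic up to 11, a pair of epimers from 12 to 15, left unspecified in the SMILES); it becomes the sp2 formyl carbon in step 10 and does not affect the configuration of the target.

Step 1
Reactants: 1 3-methylbutan-2-one
Product: 2 trimethyl[(3-methylbut-2-en-2-yl)oxy]silane
Conditions: Me3SiCl, NaI, Et3N, MeCN, rt; pentane extraction, distillation
Reagents that add atoms: chlorotrimethylsilane, C[Si](C)(C)Cl
Why: Silylation under equilibrating conditions (Me3SiI formed in the flask, amine base) should give mainly the more substituted, thermodynamic silyl enol ether, which fixes the next C–C bond at the isopropyl carbon.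

Step 2
Reactants: 2 trimethyl[(3-methylbut-2-en-2-yl)oxy]silane; 3 prop-2-enal (acrolein)
Product: 4 4-hydroxy-3,3-dimethylhex-5-en-2-one (racemic)
Conditions: BF3·OEt2 (1 equiv), CH2Cl2, −78 °C; aq. NaHCO3
Reagents that add atoms: none
Why: Mukaiyama aldol addition, in which the Lewis-acid-activated aldehyde carbon of acrolein is attacked 1,2 by the tetrasubstituted enol ether carbon, should create the quaternary C(CH3)2 carbon and the vinyl carbinol in one step; the carbinol centre is formed without control because it is erased in step 10.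

Step 3
Reactants: 4 4-hydroxy-3,3-dimethylhex-5-en-2-one
Product: 5 4-[(tert-butyldimethylsilyl)oxy]-3,3-dimethylhex-5-en-2-one (racemic)
Conditions: TBSOTf, 2,6-lutidine, CH2Cl2, −78 → 0 °C
Reagents that add atoms: tert-butyldimethylsilyl trifluoromethanesulfonate, CC(C)(C)[Si](C)(C)OS(=O)(=O)C(F)(F)F
Why: A silyl triflate with a hindered pyridine base silylates even neopentyl-type secondary alcohols, and the silyl ether blocks retro-aldol cleavage in the base-mediated step that follows.

Step 4
Reactants: 5 4-[(tert-butyldimethylsilyl)oxy]-3,3-dimethylhex-5-en-2-one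
Product: 6 4-[(tert-butyldimethylsilyl)oxy]-3,3-dimethylhexa-1,5-dien-2-yl trifluoromethanesulfonate (racemic)
Conditions: KN(SiMe3)2, THF, −78 °C; PhNTf2, −78 → 0 °C; aq. NH4Cl
Reagents that add atoms: N-phenylbis(trifluoromethanesulfonimide), O=S(=O)(N(c1ccccc1)S(=O)(=O)C(F)(F)F)C(F)(F)F
Why: The ketone can enolise only toward its methyl group (the other α-carbon is quaternary), so deprotonation and O-triflation should give the 1,1-disubstituted enol triflate regiospecifically.

Step 5
Reactants: 6 4-[(tert-butyldimethylsilyl)oxy]-3,3-dimethylhexa-1,5-dien-2-yl trifluoromethanesulfonate; 7 prop-2-yn-1-ol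
Product: 9 (2E)-6-[(tert-butyldimethylsilyl)oxy]-2,5,5-trimethyl-4-methylideneocta-2,7-dien-1-ol (racemic), via alkenylalane 8 (not isolated)
Conditions: 7, AlMe3 (3 equiv), Cp2ZrCl2 (0.25 equiv), CH2Cl2, 0 °C → rt; volatiles removed; then 6, ZnCl2, Pd(PPh3)4 (5 mol %), THF, rt → 40 °C; aq. potassium sodium tartrate
Reagents that add atoms: trimethylaluminium, C[Al](C)C
Why: Zirconium-catalysed syn-carboalumination of the terminal alkyne puts CH3 on the internal carbon and aluminium on the terminal carbon cis to each other, and Negishi-type cross-coupling of the alkenylalane (through zinc) with the enol triflate joins the two sp2 carbons with retention, so the (E) geometry (CH2OH trans to the diene carbon) follows from the syn addition.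

Step 6
Reactants: 9 (2E)-6-[(tert-butyldimethylsilyl)oxy]-2,5,5-trimethyl-4-methylideneocta-2,7-dien-1-ol; 10 isofraxidin (7-hydroxy-6,8-dimethoxy-2H-chromen-2-one)
Product: 11 7-{[(2E)-6-[(tert-butyldimethylsilyl)oxy]-2,5,5-trimethyl-4-methylideneocta-2,7-dien-1-yl]oxy}-6,8-dimethoxy-2H-chromen-2-one (racemic)
Conditions: PPh3, DIAD, THF, 0 °C → rt
Reagents that add atoms: none
Why: Mitsunobu etherification of the primary allylic alcohol with the acidic phenol should form the aryl ether by SN2 displacement while this carbon is still unhindered, which avoids a later substitution at a neopentyl position.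

Step 7
Reactants: 11 7-{[(2E)-6-[(tert-butyldimethylsilyl)oxy]-2,5,5-trimethyl-4-methylideneocta-2,7-dien-1-yl]oxy}-6,8-dimethoxy-2H-chromen-2-one; 3 prop-2-enal (acrolein)
Product: 12 (1S,2R)-4-{3-[(tert-butyldimethylsilyl)oxy]-2-methylpent-4-en-2-yl}-2-{[(6,8-dimethoxy-2-oxo-2H-chromen-7-yl)oxy]methyl}-2-methylcyclohex-3-ene-1-carbaldehyde (both configurations at the silyloxy carbon)
Conditions: acrolein (3 equiv), (5R)-5-benzyl-2,2,3-trimethylimidazolidin-4-one hydrochloride (20 mol %), MeCN/H2O 95:5, rt
Reagents that add atoms: none
Why: Acrolein condenses with the secondary amine salt to an (E)-iminium ion whose lowered LUMO engages diene 11 in an asynchronous concerted [4+2] cycloaddition, in which the unsubstituted CH2 terminus of the diene bonds to the iminium β-carbon and the α-carbon bonds to the terminus bearing CH3 and CH2OAr, and hydrolysis of the enamine/iminium product returns the catalyst and aldehyde 12. The closest known reaction type is the imidazolidinone-catalysed (iminium-activated) enantioselective Diels–Alder reaction of acrolein with 2-substituted and 1,3-disubstituted acyclic dienes. The cyclohexene ring is closed by an intermolecular suprafacial/suprafacial π4s + π2s cycloaddition that makes both σ bonds in one event, so no separate ring-closure mode applies. The quaternary carbon is set relative to the formyl-bearing carbon by the (E) geometry of the trisubstituted diene alkene (CH2OAr outside, CH3 inside) together with the endo transition state, which puts CHO cis to CH2OAr, and the absolute configuration comes from the catalyst, whose benzyl group in the (5R) series should cover the Si face of the iminium α-carbon so that the diene adds to the Re face. The step needs regio-, endo- and face-selectivity and enough reactivity at a fully substituted diene terminus: the tert-alkyl group on the internal diene carbon and the disubstituted terminus both make the CH2 terminus the nucleophilic one ("para" and "ortho" orientation agree), and the same tert-alkyl group destabilises the s-trans rotamer through allylic strain with the inside methyl, which holds the diene near the reactive s-cis form. The remote silyloxy carbon should not bias the outcome, and the terminal vinyl group and the coumarin C3–C4 double bond are not activated enough to compete.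

Step 8
Reactants: 12 (1S,2R)-4-{3-[(tert-butyldimethylsilyl)oxy]-2-methylpent-4-en-2-yl}-2-{[(6,8-dimethoxy-2-oxo-2H-chromen-7-yl)oxy]methyl}-2-methylcyclohex-3-ene-1-carbaldehyde
Product: 13 (E)-N-tosylhydrazone of 12 (both configurations at the silyloxy carbon)
Conditions: TsNHNH2, EtOH, rt
Reagents that add atoms: 4-methylbenzenesulfonohydrazide, Cc1ccc(cc1)S(=O)(=O)NN
Why: Condensation of the aldehyde with the sulfonyl hydrazide gives the tosylhydrazone under near-neutral conditions that should not touch the lactone or the silyl ether, and the α-stereocentre next to the quaternary carbon is not expected to epimerise.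

Step 9
Reactants: 13 (E)-N-tosylhydrazone of 12
Product: 15 7-{[(1S,6S)-3-{3-[(tert-butyldimethylsilyl)oxy]-2-methylpent-4-en-2-yl}-1,6-dimethylcyclohex-2-en-1-yl]methoxy}-6,8-dimethoxy-2H-chromen-2-one (both configurations at the silyloxy carbon), via N-boryl tosylhydrazine 14 (not isolated)
Conditions: catecholborane (2 equiv), CHCl3, 0 °C → rt; then NaOAc·3H2O, reflux
Reagents that add atoms: none
Why: Caglioti-type reductive deoxygenation, in which catecholborane adds hydride to the C=N carbon and acetate then triggers loss of sulfinate and of N2 from the resulting diazene, should turn CH=N into CH3 with no change at the adjacent stereocentre and without reduction of the coumarin lactone or the alkenes.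

Step 10
Reactants: 15 7-{[(1S,6S)-3-{3-[(tert-butyldimethylsilyl)oxy]-2-methylpent-4-en-2-yl}-1,6-dimethylcyclohex-2-en-1-yl]methoxy}-6,8-dimethoxy-2H-chromen-2-one
Product: 17 3-[(1S,2S,3S)-2-{[(6,8-dimethoxy-2-oxo-2H-chromen-7-yl)oxy]methyl}-2,3-dimethyl-6-(propan-2-ylidene)cyclohexyl]propanal (CNP0213227.1), via silyl enol ether 16 (not isolated)
Conditions: o-dichlorobenzene (degassed, base-washed sealed tube), 200 °C; then Bu4NF, AcOH, THF, 0 °C
Reagents that add atoms: none
Why: Thermal [3,3]-sigmatropic (siloxy-Cope) rearrangement of the 3-silyloxy-1,5-diene bonds the terminal vinyl carbon to the ring CH= and breaks the bond between the silyloxy carbon and the C(CH3)2 carbon, giving the isopropylidene group and a silyl enol ether that buffered fluoride unmasks as the aldehyde; the new ring stereocentre should arise from suprafacial, axial bond formation on the ring face anti to the CH2OAr group of the neighbouring quaternary carbon and 1,3-trans to the ring methyl (the other face would need a 1,3-diaxial contact with that methyl), and both epimers at the silyloxy carbon converge because that carbon becomes sp2.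

**Compound list**

1 | 3-methylbutan-2-one | CC(=O)C(C)C | starting material
2 | trimethyl[(3-methylbut-2-en-2-yl)oxy]silane | CC(C)=C(C)O[Si](C)(C)C | intermediate
3 | prop-2-enal (acrolein) | C=CC=O | starting material
4 | 4-hydroxy-3,3-dimethylhex-5-en-2-one (racemic) | CC(=O)C(C)(C)C(O)C=C | intermediate
5 | 4-[(tert-butyldimethylsilyl)oxy]-3,3-dimethylhex-5-en-2-one (racemic) | CC(=O)C(C)(C)C(O[Si](C)(C)C(C)(C)C)C=C | intermediate
6 | 4-[(tert-butyldimethylsilyl)oxy]-3,3-dimethylhexa-1,5-dien-2-yl trifluoromethanesulfonate (racemic) | C=C(OS(=O)(=O)C(F)(F)F)C(C)(C)C(O[Si](C)(C)C(C)(C)C)C=C | intermediate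
7 | prop-2-yn-1-ol | C#CCO | starting material
8 | dimethyl{(1E)-3-[(dimethylalumanyl)oxy]-2-methylprop-1-en-1-yl}alumane (not isolated) | C[Al](C)/C=C(\C)CO[Al](C)C | intermediate
9 | (2E)-6-[(tert-butyldimethylsilyl)oxy]-2,5,5-trimethyl-4-methylideneocta-2,7-dien-1-ol (racemic) | OC/C(C)=C/C(=C)C(C)(C)C(O[Si](C)(C)C(C)(C)C)C=C | intermediate
10 | isofraxidin (7-hydroxy-6,8-dimethoxy-2H-chromen-2-one) | COc1cc2ccc(=O)oc2c(OC)c1O | starting material
11 | 7-{[(2E)-6-[(tert-butyldimethylsilyl)oxy]-2,5,5-trimethyl-4-methylideneocta-2,7-dien-1-yl]oxy}-6,8-dimethoxy-2H-chromen-2-one (racemic) | COc1cc2ccc(=O)oc2c(OC)c1OC/C(C)=C/C(=C)C(C)(C)C(O[Si](C)(C)C(C)(C)C)C=C | intermediate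
12 | (1S,2R)-4-{3-[(tert-butyldimethylsilyl)oxy]-2-methylpent-4-en-2-yl}-2-{[(6,8-dimethoxy-2-oxo-2H-chromen-7-yl)oxy]methyl}-2-methylcyclohex-3-ene-1-carbaldehyde (both configurations at the silyloxy carbon) | COc1cc2ccc(=O)oc2c(OC)c1OC[C@@]1(C)[C@@H](C=O)CCC(C(C)(C)C(O[Si](C)(C)C(C)(C)C)C=C)=C1 | intermediate
13 | (E)-N-tosylhydrazone of 12 (both configurations at the silyloxy carbon) | COc1cc2ccc(=O)oc2c(OC)c1OC[C@@]1(C)[C@@H](/C=N/NS(=O)(=O)c2ccc(C)cc2)CCC(C(C)(C)C(O[Si](C)(C)C(C)(C)C)C=C)=C1 | intermediate
14 | N-(1,3,2-benzodioxaborol-2-yl)-N'-tosylhydrazine formed from 13 (not isolated) | COc1cc2ccc(=O)oc2c(OC)c1OC[C@@]1(C)[C@@H](CN(NS(=O)(=O)c2ccc(C)cc2)B2Oc3ccccc3O2)CCC(C(C)(C)C(O[Si](C)(C)C(C)(C)C)C=C)=C1 | intermediate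
15 | 7-{[(1S,6S)-3-{3-[(tert-butyldimethylsilyl)oxy]-2-methylpent-4-en-2-yl}-1,6-dimethylcyclohex-2-en-1-yl]methoxy}-6,8-dimethoxy-2H-chromen-2-one (both configurations at the silyloxy carbon) | COc1cc2ccc(=O)oc2c(OC)c1OC[C@@]1(C)[C@@H](C)CCC(C(C)(C)C(O[Si](C)(C)C(C)(C)C)C=C)=C1 | intermediate
16 | 7-{[(1S,2S,6S)-2-{3-[(tert-butyldimethylsilyl)oxy]prop-2-en-1-yl}-1,6-dimethyl-3-(propan-2-ylidene)cyclohexyl]methoxy}-6,8-dimethoxy-2H-chromen-2-one (not isolated) | COc1cc2ccc(=O)oc2c(OC)c1OC[C@@]1(C)[C@@H](C)CCC(=C(C)C)[C@@H]1CC=CO[Si](C)(C)C(C)(C)C | intermediate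
17 | 3-[(1S,2S,3S)-2-{[(6,8-dimethoxy-2-oxo-2H-chromen-7-yl)oxy]methyl}-2,3-dimethyl-6-(propan-2-ylidene)cyclohexyl]propanal (CNP0213227.1) | COc1cc2ccc(=O)oc2c(OC)c1OC[C@@]1(C)[C@@H](C)CCC(=C(C)C)[C@@H]1CCC=O | target

**Step count and risks**

Total step count: 10. Longest linear sequence: 10 steps (1 → 17); compounds 3, 7 and 10 enter as bought materials.

Steps most likely to fail:

Step 7. The cycloaddition may be too slow at the fully substituted diene terminus, or endo and facial control may erode if bond formation becomes stepwise. The fallback sets out from 11 and changes the dienophile to an auxiliary-bound acrylimide activated by chelation. (4R)-3-Acryloyl-4-benzyl-1,3-oxazolidin-2-one with Et2AlCl (CH2Cl2, −78 °C) should give the endo N-acyloxazolidinone cycloadduct F1, the diene adding anti to the benzyl group of the chelated s-cis imide, that is to the same Re face of the α-carbon. LiSEt (THF, 0 °C) should then exchange the auxiliary for sulfur to give the S-ethyl thioester F2, and Fukuyama reduction (Et3SiH, 10% Pd/C, acetone, rt) comes back to the route at aldehyde 12.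

Step 10. Bond formation at the ring carbon next to the quaternary centre may need temperatures at which face selectivity drops or the silyl ether decomposes. The fallback sets out from 15 and runs the shift as a charge-accelerated rearrangement of the free alkoxide at low temperature. Bu4NF (THF, rt) should free the secondary allylic alcohol F3; KN(SiMe3)2 with 18-crown-6 (THF, −78 → 0 °C) should trigger the anionic oxy-Cope shift to the potassium enolate F4, and a cold pH 7 buffer quench comes back to the route at 17.

Step 5. Methyl transfer from aluminium to palladium may compete with alkenyl transfer, and carboalumination of the propargylic alkoxide may stay incomplete. The fallback sets out from 7 and 6 and couples two isolated partners. Carboalumination of 7 as in step 5 followed by I2 (THF, −30 °C) should give (2E)-3-iodo-2-methylprop-2-en-1-ol F5. Miyaura borylation of 6 (B2pin2, PdCl2(PPh3)2, PPh3, KOPh, toluene, 50 °C) should give the alkenyl pinacol boronate F6. Suzuki coupling of F5 with F6 (Pd(PPh3)4, K3PO4, THF/H2O, 50 °C) comes back to the route at 9.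

**Further compounds**

F1 | step 7 | (4R)-4-benzyl-3-{[(1S,2R)-4-{3-[(tert-butyldimethylsilyl)oxy]-2-methylpent-4-en-2-yl}-2-{[(6,8-dimethoxy-2-oxo-2H-chromen-7-yl)oxy]methyl}-2-methylcyclohex-3-en-1-yl]carbonyl}-1,3-oxazolidin-2-one | COc1cc2ccc(=O)oc2c(OC)c1OC[C@@]1(C)[C@@H](C(=O)N2[C@H](Cc3ccccc3)COC2=O)CCC(C(C)(C)C(O[Si](C)(C)C(C)(C)C)C=C)=C1
F2 | step 7 | S-ethyl (1S,2R)-4-{3-[(tert-butyldimethylsilyl)oxy]-2-methylpent-4-en-2-yl}-2-{[(6,8-dimethoxy-2-oxo-2H-chromen-7-yl)oxy]methyl}-2-methylcyclohex-3-ene-1-carbothioate | COc1cc2ccc(=O)oc2c(OC)c1OC[C@@]1(C)[C@@H](C(=O)SCC)CCC(C(C)(C)C(O[Si](C)(C)C(C)(C)C)C=C)=C1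
F3 | step 10 | 7-{[(1S,6S)-3-(3-hydroxy-2-methylpent-4-en-2-yl)-1,6-dimethylcyclohex-2-en-1-yl]methoxy}-6,8-dimethoxy-2H-chromen-2-one | COc1cc2ccc(=O)oc2c(OC)c1OC[C@@]1(C)[C@@H](C)CCC(C(C)(C)C(O)C=C)=C1
F4 | step 10 | potassium enolate of 17 | COc1cc2ccc(=O)oc2c(OC)c1OC[C@@]1(C)[C@@H](C)CCC(=C(C)C)[C@@H]1CC=C[O-].[K+]
F5 | step 5 | (2E)-3-iodo-2-methylprop-2-en-1-ol | OC/C(C)=C/I
F6 | step 5 | tert-butyl{[4,4-dimethyl-5-(4,4,5,5-tetramethyl-1,3,2-dioxaborolan-2-yl)hexa-1,5-dien-3-yl]oxy}dimethylsilane | C=C(B1OC(C)(C)C(C)(C)O1)C(C)(C)C(O[Si](C)(C)C(C)(C)C)C=C
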